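**Assumptions:** The target has no stereocenters and no E/Z element (the prenyl alkene is CMe2=), so it is achiral and "single enantiomer" is moot. Methyl 1,4-dihydroxy-2-naphthoate is taken as commercial; if not, it comes from 1,4-dihydroxy-2-naphthoic acid by Fischer esterification.

## Retrosynthetic overview
1. Rubioncolin C is a 2-aryloxy-1,4-naphthoquinone. Disconnect the quinone C2–O bond (addition–elimination on 2-bromo-1,4-naphthoquinone) to give the phenol 3-prenyl-DHNA methyl ester.
2. Disconnect the C3 prenyl group (Friedel–Crafts allylation of the hydroquinone ring) to give methyl 1,4-dihydroxy-2-naphthoate and prenol.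
3. No rings are built. Both naphthalene systems are already present in the commercial starting materials.
4. The 1-OH is chelated to the C2 ester, so the free 4-OH is the site that gets arylated. This is why the prenyl group goes on first.

## Forward route

**Step 1**
Reactants: **1** methyl 1,4-dihydroxy-2-naphthoate; **2** prenol (3-methylbut-2-en-1-ol)
Product: **3** methyl 1,4-dihydroxy-3-(3-methylbut-2-en-1-yl)-2-naphthoate
Conditions: BF3·OEt2, dioxane, 0 °C → rt, N2
Reagents that add atoms: prenol, CC(C)=CCO (reactant **2**, supplies the prenyl group); none other
Why: Friedel–Crafts allylation through the prenyl cation puts the prenyl group on the only free carbon of the electron-rich hydroquinone ring (C3, ortho to the 4-OH), and attack at the unhindered CH2 terminus gives the normal prenyl chain. No stereocenter forms.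

**Step 2**
Reactants: **3**; **4** 2-bromo-1,4-naphthoquinone
Product: **5** Rubioncolin C, methyl 1-hydroxy-3-prenyl-4-[(1,4-dioxo-1,4-dihydronaphthalen-2-yl)oxy]-2-naphthoate
Conditions: K2CO3 (1.1 equiv), DMF, 0 °C → rt, N2, dark; **4** (1.2 equiv) added dropwise
Reagents that add atoms: none (the bromoquinone **4** is the reactant; K2CO3 only removes HBr)
Why: The 4-phenoxide adds to C3 of the bromoquinone (oxa-Michael) and loses HBr, an addition–elimination (SNV) that leaves the aryloxy group at C2 of the quinone. The 1-OH stays free because it is hydrogen-bonded to the ester, so only the 4-OH is arylated. No stereocenter forms.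

## Compound list
1 | methyl 1,4-dihydroxy-2-naphthoate | COC(=O)c1cc(O)c2ccccc2c1O | starting material
2 | prenol (3-methylbut-2-en-1-ol) | CC(C)=CCO | starting material
3 | methyl 1,4-dihydroxy-3-prenyl-2-naphthoate | COC(=O)c1c(CC=C(C)C)c(O)c2ccccc2c1O | intermediate
4 | 2-bromo-1,4-naphthoquinone | BrC1=CC(=O)c2ccccc2C1=O | starting material
5 | Rubioncolin C (achiral, no stereocenters) | COC(=O)c1c(CC=C(C)C)c(OC2=CC(=O)c3ccccc3C2=O)c2ccccc2c1O | target

**Total steps:** 2. **Longest linear sequence:** 2 steps from **1**.

## Three most likely failure points
1. **Step 1, prenylation.** Acid can cyclize the new prenyl group onto the 4-OH to give a 2,2-dimethylchroman. The electron-rich hydroquinone can also oxidize to the quinone, or O-prenylate instead of C-prenylate.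
   - Fallback: brominate **1** at C3 (NBS), protect both OH groups as MOM ethers, and couple with prenyl-SnBu3 under Pd catalysis (Stille, α-selective). Then remove the MOM groups.
2. **Step 2, redox exchange.** The hydroquinone **3** can be oxidized by the bromoquinone **4** instead of substituting it, giving the bromohydroquinone and the quinone of **3**.
   - Fallback: do a Cu-catalyzed Ullmann C–O coupling of **3** with 2-bromo-1,4-dimethoxynaphthalene. Then unmask the quinone by low-temperature oxidative demethylation with CAN, after acetylating the 1-OH so the other ring survives.
3. **Step 2, reactivity and selectivity.** The 4-phenoxide is flanked by the prenyl group and a peri C–H, so it is hindered. This could give low conversion, or arylation at the chelated 1-OH.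
   - Fallback: convert lawsone to 2-tosyloxy-1,4-naphthoquinone and couple it with **3** by Pd/tBuBrettPhos-catalyzed C–O coupling. The catalyst, not the phenoxide basicity, then controls the coupling.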